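**Assumption:** cembrane numbering is used (C16 lactone carbonyl, lactone O on C14, C17 exocyclic CH2). The target SMILES decodes to 1S,3R,4S,7R,8S,12S,13R,14R, with a cis-fused lactone and a cis-2,5-oxolane. Commodity reagents that add atoms are given with SMILES inside each step and are not numbered.

## Retrosynthetic overview

1. The oxolane is made last: target ⇐ AcOH-terminated transannular epoxide-opening cascade of a (3R,4R,7R,8R)-bis-epoxide ⇐ macrocyclic 3E,7E-diene.
2. The 14-membered carbocycle and the cis-α-methylene-γ-lactone are made together by forming C1–C14 in an indium-catalysed electroreductive intramolecular Barbier allylation.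
3. The open chain comes from cross-metathesis (C1=C15) with methyl 2-(bromomethyl)acrylate and a Cu-catalysed sp3–sp3 coupling (C9–C10).
4. C10–C14 comes from (R)-3-hydroxy-γ-butyrolactone (C13 bought, C12 by trans dianion methylation); C1–C9 comes from geranyl acetate.
5. Ring order: macrocycle + lactone (step 12), then oxolane (step 15).

## Route

**Step 1**
Reactants: 1, geranyl acetate
Product: 2, (2E,6E)-8-hydroxy-3,7-dimethylocta-2,6-dien-1-yl acetate
Conditions: SeO2 (0.3 equiv), t-BuOOH, salicylic acid (cat.), CH2Cl2, rt
Reagents that add atoms: tert-butyl hydroperoxide, CC(C)(C)OO (oxygen source); selenium dioxide, O=[Se]=O (oxygen relay)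
Why: SeO2/TBHP allylic oxidation (ene/[2,3] sequence) hits the E-methyl of the terminal alkene because the allylic acetate deactivates the 2,3-alkene; no stereocentre is formed.

**Step 2**
Reactants: 2
Product: 3, (2E,6E)-2,6-dimethyldeca-2,6,9-trien-1-ol
Conditions: vinylMgBr (3 equiv), Li2CuCl4 (5 mol %), THF, −20 → 0 °C
Reagents that add atoms: vinylmagnesium bromide, C=C[Mg]Br
Why: Cu-catalysed (Fouquet–Schlosser type) SN2 substitution of the primary allylic acetate is α-selective and keeps the E geometry, while the C8 alkoxide is not a leaving group.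

**Step 3**
Reactants: 3
Product: 4, (2E,6E)-1-bromo-2,6-dimethyldeca-2,6,9-triene
Conditions: MsCl, Et3N, CH2Cl2, −40 °C; then LiBr, THF, 0 °C
Reagents that add atoms: lithium bromide, [Li+].[Br-]
Why: Mesylation followed by SN2 bromide displacement converts the primary allylic alcohol without allylic transposition.

**Step 4**
Reactants: 5, (R)-3-hydroxy-γ-butyrolactone [(4R)-4-hydroxyoxolan-2-one]
Product: 6, (3R,4R)-4-hydroxy-3-methyloxolan-2-one (trans)
Conditions: LDA (2.2 equiv), THF, −78 °C; MeI, DMPU, −78 → −40 °C
Reagents that add atoms: iodomethane, CI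
Why: Alkylation of the β-hydroxy lactone dianion (cyclic Fráter–Seebach alkylation) occurs anti to the C4–OLi group, so the bought carbinol centre (future C13) sets the methyl centre (future C12) trans on the ring, which is the syn Me/O relationship of the open chain.

**Step 5**
Reactants: 6
Product: 7, (3R,4R)-3-methyloxolane-2,4-diol (lactol, anomer mixture)
Conditions: DIBAL-H (2.1 equiv), CH2Cl2, −78 °C
Reagents that add atoms: none
Why: Low-temperature DIBAL reduction stops at the tetrahedral aluminate and gives the lactol; neither stereocentre is touched.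

**Step 6**
Reactants: 7
Product: 8, (2R,3S)-3-methylpent-4-ene-1,2-diol
Conditions: Ph3PCH3Br (3.5 equiv), KOt-Bu, THF, 0 °C → rt
Reagents that add atoms: methyltriphenylphosphonium bromide, C[P+](c1ccccc1)(c1ccccc1)c1ccccc1.[Br-]
Why: Wittig methylenation of the open hydroxy-aldehyde form of the lactol, as with 2-deoxy-sugar lactols, adds the carbon that becomes C10 and leaves both stereocentres as set.

**Step 7**
Reactants: 8
Product: 9, (4R)-4-[(2S)-but-3-en-2-yl]-2,2-dimethyl-1,3-dioxolane
Conditions: Me2C(OMe)2, PPTS (cat.), CH2Cl2, rt
Reagents that add atoms: 2,2-dimethoxypropane, COC(C)(C)OC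
Why: Acetonide formation on the terminal 1,2-diol protects it for the organometallic steps.

**Step 8**
Reactants: 9
Product: 10, (4R)-4-[(2S)-4-iodobutan-2-yl]-2,2-dimethyl-1,3-dioxolane
Conditions: Cp2Zr(H)Cl, THF, rt; then I2, 0 °C
Reagents that add atoms: iodine, II
Why: Schwartz hydrozirconation puts Zr on the terminal carbon of the only alkene, and iodinolysis gives the primary iodide in one pot.

**Step 9**
Reactants: 10 and 4
Product: 11, (2R,3S,7E,11E)-3,7,11-trimethylpentadeca-7,11,14-triene-1,2-diol
Conditions: 10, t-BuLi (2.1 equiv), Et2O, −78 °C; MgBr2·OEt2; then 4, Li2CuCl4 (3 mol %), THF, −40 → 0 °C; then PPTS, MeOH, 40 °C (acetonide cleavage, telescoped)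
Reagents that add atoms: none (both partners are numbered reactants)
Why: I/Li exchange and transmetalation give a primary alkyl Grignard that undergoes Li2CuCl4-catalysed α-selective sp3–sp3 coupling with the allylic bromide (C9–C10, E retained), and mild acid methanolysis then frees the diol.

**Step 10**
Reactants: 11 and 12, methyl 2-(bromomethyl)acrylate
Product: 13, methyl (2Z,5E,9E,14S,15R)-2-(bromomethyl)-15,16-dihydroxy-6,10,14-trimethylhexadeca-2,5,9-trienoate
Conditions: 12 (4 equiv), Hoveyda–Grubbs II (7 mol %), 1,4-benzoquinone (15 mol %), CH2Cl2, 40 °C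
Reagents that add atoms: methyl 2-(bromomethyl)acrylate (12), C=C(CBr)C(=O)OC
Why: Olefin cross-metathesis engages only the monosubstituted alkene (the trisubstituted alkenes are spectators) and gives the thermodynamic isomer with the chain trans to the ester, i.e. the (Z)-2-(bromomethyl)enoate; benzoquinone suppresses isomerisation of the skipped diene.

**Step 11**
Reactants: 13
Product: 14, methyl (2Z,5E,9E,14S,15R)-2-(bromomethyl)-15-hydroxy-6,10,14-trimethyl-16-oxohexadeca-2,5,9-trienoate (used crude)
Conditions: TEMPO (10 mol %), PhI(OAc)2 (1.1 equiv), dry CH2Cl2, rt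
Reagents that add atoms: none
Why: Oxoammonium (TEMPO) oxidation is selective for the primary over the secondary hydroxyl and stops at the aldehyde under anhydrous conditions, leaving the allylic bromide and alkenes intact.

**Step 12**
Reactants: 14
Product: 15, (1S,3E,7E,12S,13R,14R)-13-hydroxycembra-3,7,15(17)-trien-16,14-olide (14-membered carbocycle cis-fused to an α-methylene-γ-butyrolactone)
Conditions: InCl3 (20 mol %), undivided cell, Al anode / RVC cathode, Bu4NBr (0.1 M), THF–H2O 9:1, 3 mA constant current (about 2.5 F/mol), 14 added by syringe pump over 12 h (final 2 mM), rt; then TsOH·H2O (cat.), CH2Cl2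
Reagents that add atoms: none
Why: Proposed new method: an indium-catalysed electroreductive intramolecular Barbier allylation–lactonisation, in which cathodic reduction of In(III) to In(I) (far easier than direct reduction of the allylic bromide, enoate or aldehyde) is followed by oxidative addition to the 2-(bromomethyl)enoate to give an ester-coordinated (Z)-allylindium(III); this adds through C1 to the In-chelated α-hydroxy aldehyde (Cram chelate gives 13,14-syn, so 14R) via a chair transition state (syn C14/C1, so 1S and a cis lactone), the γ-alkoxide lactonises with loss of MeOH, In(III) is returned to the cathode, and the current limits the standing concentration of allylindium so ring closure beats oligomerisation; the closest known reactions are stoichiometric In(0)-mediated aqueous Barbier lactonisations of 2-(bromomethyl)acrylates with α-hydroxy aldehydes and electro-regenerated In(I)-catalysed intermolecular allylation, neither shown for macrocyclisation.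

**Step 13**
Reactants: 15
Product: 16, (1S,3E,7E,12S,13R,14R)-13-acetoxycembra-3,7,15(17)-trien-16,14-olide
Conditions: Ac2O, pyridine, DMAP (cat.), CH2Cl2, 0 °C → rt
Reagents that add atoms: acetic anhydride, CC(=O)OC(C)=O
Why: Standard O-acetylation of the only free (secondary) hydroxyl, done before the C3 hydroxyl exists so no later differentiation is needed.

**Step 14**
Reactants: 16
Product: 17, (1S,3R,4R,7R,8R,12S,13R,14R)-13-acetoxy-3,4:7,8-diepoxycembr-15(17)-en-16,14-olide
Conditions: dimethyldioxirane (2.4 equiv), acetone/CH2Cl2, −20 → 0 °C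
Reagents that add atoms: dimethyldioxirane, CC1(C)OO1
Why: Electrophilic epoxidation takes the two electron-rich trisubstituted E-alkenes and leaves the electron-poor methylene lactone; peripheral attack on the macrocycle conformer that holds both vinylic methyls on the same face is expected to give both epoxides in the same sense (3R,4R,7R,8R), so these centres are set by the ring stereocentres.

**Step 15**
Reactants: 17
Product: 18, target, (1S,3R,4S,7R,8S,12S,13R,14R)-8,13-diacetoxy-3-hydroxy-4,7-epoxycembr-15(17)-en-16,14-olide
Conditions: AcOH/CH2Cl2 (1:3), CSA (10 mol %), 0 °C → rt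
Reagents that add atoms: acetic acid, CC(=O)O
Why: In an acid-triggered transannular epoxide-opening cascade the 7,8-epoxide oxygen attacks the protonated 3,4-epoxide at tertiary C4 (5-membered closure, inversion to 4S, C3 keeps its oxygen as the free 3R-OH) and acetic acid opens the resulting epoxonium at tertiary C8 with inversion (8S-OAc, 7R retained), giving the cis-oxolane and the tertiary acetate without any hydroxyl differentiation.

## Compound list

1 | geranyl acetate | CC(C)=CCC/C(C)=C/COC(C)=O | starting material
2 | (2E,6E)-8-hydroxy-3,7-dimethylocta-2,6-dien-1-yl acetate | OC/C(C)=C/CC/C(C)=C/COC(C)=O | intermediate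
3 | (2E,6E)-2,6-dimethyldeca-2,6,9-trien-1-ol | OC/C(C)=C/CC/C(C)=C/CC=C | intermediate
4 | (2E,6E)-1-bromo-2,6-dimethyldeca-2,6,9-triene | BrC/C(C)=C/CC/C(C)=C/CC=C | intermediate
5 | (R)-3-hydroxy-γ-butyrolactone, (4R)-4-hydroxyoxolan-2-one | O=C1C[C@@H](O)CO1 | starting material
6 | (3R,4R)-4-hydroxy-3-methyloxolan-2-one | C[C@@H]1[C@@H](O)COC1=O | intermediate
7 | (3R,4R)-3-methyloxolane-2,4-diol (lactol, anomer mixture) | C[C@@H]1[C@@H](O)COC1O | intermediate
8 | (2R,3S)-3-methylpent-4-ene-1,2-diol | C=C[C@H](C)[C@@H](O)CO | intermediate
9 | (4R)-4-[(2S)-but-3-en-2-yl]-2,2-dimethyl-1,3-dioxolane | C=C[C@H](C)[C@@H]1COC(C)(C)O1 | intermediate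
10 | (4R)-4-[(2S)-4-iodobutan-2-yl]-2,2-dimethyl-1,3-dioxolane | ICC[C@H](C)[C@@H]1COC(C)(C)O1 | intermediate
11 | (2R,3S,7E,11E)-3,7,11-trimethylpentadeca-7,11,14-triene-1,2-diol | C=CC/C=C(C)/CC/C=C(C)/CCC[C@H](C)[C@@H](O)CO | intermediate
12 | methyl 2-(bromomethyl)acrylate | C=C(CBr)C(=O)OC | starting material
13 | methyl (2Z,5E,9E,14S,15R)-2-(bromomethyl)-15,16-dihydroxy-6,10,14-trimethylhexadeca-2,5,9-trienoate | COC(=O)/C(CBr)=C/C/C=C(C)/CC/C=C(C)/CCC[C@H](C)[C@@H](O)CO | intermediate
14 | methyl (2Z,5E,9E,14S,15R)-2-(bromomethyl)-15-hydroxy-6,10,14-trimethyl-16-oxohexadeca-2,5,9-trienoate | COC(=O)/C(CBr)=C/C/C=C(C)/CC/C=C(C)/CCC[C@H](C)[C@@H](O)C=O | intermediate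
15 | (1S,3E,7E,12S,13R,14R)-13-hydroxycembra-3,7,15(17)-trien-16,14-olide | C=C1C(=O)O[C@H]2[C@H](O)[C@@H](C)CCC/C(C)=C/CC/C(C)=C/C[C@@H]12 | intermediate
16 | (1S,3E,7E,12S,13R,14R)-13-acetoxycembra-3,7,15(17)-trien-16,14-olide | C=C1C(=O)O[C@H]2[C@H](OC(C)=O)[C@@H](C)CCC/C(C)=C/CC/C(C)=C/C[C@@H]12 | intermediate
17 | (1S,3R,4R,7R,8R,12S,13R,14R)-13-acetoxy-3,4:7,8-diepoxycembr-15(17)-en-16,14-olide | C=C1C(=O)O[C@H]2[C@H](OC(C)=O)[C@@H](C)CCC[C@@]3(C)O[C@@H]3CC[C@@]4(C)O[C@@H]4C[C@@H]12 | intermediate
18 | (1S,3R,4S,7R,8S,12S,13R,14R)-8,13-diacetoxy-3-hydroxy-4,7-epoxycembr-15(17)-en-16,14-olide (CID10479028) | C=C1C(=O)O[C@H]2[C@H](OC(C)=O)[C@@H](C)CCC[C@](C)(OC(C)=O)[C@H]3CC[C@](C)(O3)[C@H](O)C[C@@H]12 | target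

## Summary

Total steps: 15.
Longest linear sequence: 12 steps (5 → 18, steps 4–15); the geranyl arm is 3 steps (steps 1–3).

Three steps most likely to fail:

1. **Step 12 (proposed new electro-indium macrocyclisation).** Risks are slow In turnover, oligomerisation, or loss of the chelate/chair control in the ring-forming transition state. Fallback (known chemistry, different order of ring formation): make the C1–C14 bond and the lactone intermolecularly with stoichiometric In(0) in THF/H2O between the CM product of 3 with 12 and the α-hydroxy aldehyde from 8. Then vinylate the C9 allylic carbonate (Pd), close the ring by RCM at C10=C11, and reduce that alkene with diimide while the methylene lactone is masked as its Me2NH adduct.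

2. **Step 14 (and its consequence in step 15).** The facial selectivity of the double epoxidation rests on macrocyclic conformational control, and the cascade can divert to 4,8-bridged oxanes. Fallback: a stepwise, hydroxyl-directed sequence. Mono-epoxidise C7=C8, open it with AcOH to the 7-hydroxy-8-acetate, then use VO(acac)2/t-BuOOH epoxidation of the bishomoallylic C3=C4 alkene directed by the C7 hydroxyl, with in-situ 5-exo closure to the oxolane.

3. **Step 10 (cross-metathesis with methyl 2-(bromomethyl)acrylate on a skipped diene).** Risks are alkene isomerisation or low conversion to the trisubstituted enoate. Fallback: abandon metathesis and build the bromo-enoate from an aldehyde. Carry C2 as the allylic acetate through the Cu coupling (8-bromogeranyl acetate in place of 4), then convert acetate → bromide → nitrile → β,γ-unsaturated aldehyde (DIBAL), form the Baylis–Hillman adduct with methyl acrylate, and brominate SN2′ with NBS/Me2S to the same (Z)-bromide.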